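Read the 3 questions as one: how much E is left in each flask, since what E loses turns up as J. In gamma at 120 s, the two still sum to 100% of the charge.

| flask | E | D | Z | remark | time |
|---|---|---|---|---|---|
| delta | 39 mM (fed, over 6.0 s) | 9.4 mM (held) | 0.39 mM | run made earlier |  |
| gamma | 39 mM (fed, over 6.0 s) | 9.4 mM (held) | 0.58 mM | run made earlier |  |
| amber | 39 mM (fed, over 6.0 s) | 9.4 mM (held) | 0.78 mM |  | 2.5 min |
| grey | 39 mM | 9.4 mM | 0.78 mM | everything together at the start | 1.2 min |

| run | time / s | J / % | E / % |
|---|---|---|---|
| delta | 15.0 | 8.7 | 89.7 |
| delta | 40.0 | 21.6 | 79.5 |
| delta | 80.0 | 35.0 | 67.0 |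
| delta | 120 | 40.4 | 60.0 |
| gamma | 30.0 | 20.0 | 81.2 |
| gamma | 60.0 | 29.5 | 68.6 |
| gamma | 90.0 | 37.1 | 63.3 |
| gamma | 120 | 43.1 | 57.2 |

(each reading ± 1 percentage point)

- which of the two ends with the higher amount of J, in percent of the E charged ("neither" if they lie within 2 percentage points) (amber / grey / neither)
- J at the end, in percent of the E charged, amber
- J at the end, in percent of the E charged, grey

- at the start none of G is dissolved
- steps thought possible: 2 Z -> Q; E + G + Z -> Z + J; D <-> G

Try the plainest estimate first, a pseudo-first-order fall of E with Z and G standing still. Gamma's 68.6% left at 60.0 s should then square to 47.1% at 120 s, but the reading is 57.2%, so drop it.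

Let Z die instead by the step 2 Z -> Q. Once the start is forgotten, Z falls as one over time, so with G steady ln(E left) drops by equal steps for equal ratios of time. Measure that step in gamma from 60.0 s to 120 s: it gives 0.262. This drop of ln(E left) per unit of ln(time) is the decay slope. Delta from 40.0 s to 120 s gives 0.256, about the same on a smaller charge of Z.

Now object: G starts at zero, so do not run the slope from time zero. Anchor it on a late reading instead.

Object again: amber is charged with more Z than gamma. Delta and gamma at 120 s give a slope against the Z charge of 0.120, smaller than the time slope, though it rests on a gap of 2.8 percentage points with 1 point of scatter on each reading. Apply both slopes to gamma's reading. On this estimate amber keeps 52.1% of its E, which means 47.9% of J, and grey keeps 63.1%, which means 36.9% of J. Gamma and amber are fed and grey is not, but set that difference aside in this estimate, since the feed of 6.0 s is short against grey's 72 s.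

The forecast says amber, with 50% for amber and 36% for grey, holding that “the dying catalyst limits the gain”. This reckoning gives the same winner but lies 2.1 points lower on amber and 0.90 points higher on grey.

The flasks give 46.6% of J in amber and 35.0% in grey, so amber ends higher.

    2 Z → Q (k = 144 L mol⁻¹ s⁻¹)
    E + G + Z → Z + J (k = 9740 L² mol⁻² s⁻¹)
    D ⇌ G, rate k3*(csat - [G]) (kL = 0.0958 s⁻¹)

E left stands at 53% in amber and 65% in grey. Carry the slope back from amber's end to the amber charge read at 1.5 min: it gives 61.1% of E left, and that flask holds 62%.

Readings and results were generated by integration with constants of no real substance, and the scatter is random.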